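## Plan

- **Numbering and cuts.** Isoflavan numbering is used: ring A is C4a–C8a, ring C is O1–C4, ring B is C1'–C6', and the pyran is ring D. The retrosynthesis cuts, in order: the two MOM ethers; ring D at C2'–O and C3'–CH= together; the C4 oxygen and the ring C unsaturation; C3–C1'; ring C.
- **Enabling feature.** In ring B the ring D oxygen (on C2') and the ring D vinyl carbon (on C3') sit on adjacent carbons directly beside the C4' oxygen. This is the imprint of a 3-alkoxyaryne C2'≡C3'. The O–C(CH3)2–CH=CH chain is the closed valence isomer of the o-quinone methide that this aryne forms with 3-methylbut-2-enal.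
- **Regiocontrol.** The C4' oxygen polarises the aryne so that O ends on C2' and CH on C3'. This removes the 2'-O/4'-O and C3'/C5' ambiguity of phenol-based chromene annulations.
- **Forward order.** One 2'-O-carbamate steers two ortho metalations of ring B (SiMe3 to C3', boron to C1'). Ring C is closed as a 3-iodochromone. Suzuki–Miyaura coupling joins C3–C1'. Reduction gives the chroman, carbamate-to-triflate exchange arms the aryne, and ring D closes last.
- **Stereochemistry.** C3 (R) comes from asymmetric transfer hydrogenation with dynamic kinetic resolution by an (R,R)-TsDPEN ruthenium catalyst. The helper carbinol centre at C4 is erased by hydrogenolysis, and nothing later touches C3.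

Key step: step 13

Remark on the chemistry: 1, 8 and 18 are taken as commercial. Compound 13 is drawn without configuration because C3 racemises under the conditions. Compound 20 is a transient mixture of epimers at the oxete carbon.

## Route

Step 1
Reactants: 1 resorcinol
Product: 2 3-hydroxyphenyl N,N-diethylcarbamate
Conditions: Et2NCOCl (0.5 equiv), K2CO3, MeCN, reflux
Reagents that add atoms: diethylcarbamoyl chloride, CCN(CC)C(=O)Cl
Why: O-Carbamoylation of a phenoxide (acyl substitution); with the symmetric diol in twofold excess the reaction should stop at the mono-carbamate, and the leftover resorcinol goes into the aqueous wash.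

Step 2
Reactants: 2 3-hydroxyphenyl N,N-diethylcarbamate
Product: 3 3-(methoxymethoxy)phenyl N,N-diethylcarbamate
Conditions: MOMCl, K2CO3, acetone, rt
Reagents that add atoms: chloromethyl methyl ether (MOMCl), COCCl
Why: Williamson-type O-alkylation of the remaining phenol; the MOM ether is the second directing group for the metalations and the fluoride-stable mask of the future 4'-OH.

Step 3
Reactants: 3 3-(methoxymethoxy)phenyl N,N-diethylcarbamate
Product: 5 3-(methoxymethoxy)-2-(trimethylsilyl)phenyl N,N-diethylcarbamate, via 2-lithio carbamate 4 (not isolated)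
Conditions: s-BuLi, TMEDA, THF, −78 °C; then TMSCl, −78 °C → rt
Reagents that add atoms: chlorotrimethylsilane (TMSCl), C[Si](C)(C)Cl
Why: Directed ortho metalation; the carbamate and the OMOM group stand 1,3 to each other and cooperate, so deprotonation should occur at the carbon between them, and the cold silyl quench forestalls the anionic ortho-Fries shift.

Step 4
Reactants: 5 3-(methoxymethoxy)-2-(trimethylsilyl)phenyl N,N-diethylcarbamate
Product: 7 3-(methoxymethoxy)-6-(4,4,5,5-tetramethyl-1,3,2-dioxaborolan-2-yl)-2-(trimethylsilyl)phenyl N,N-diethylcarbamate, via 6-lithio carbamate 6 (not isolated)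
Conditions: s-BuLi, TMEDA, THF, −78 °C; then iPrOBpin, −78 °C → rt; aqueous work-up
Reagents that add atoms: 2-isopropoxy-4,4,5,5-tetramethyl-1,3,2-dioxaborolane (iPrOBpin), CC(C)OB1OC(C)(C)C(C)(C)O1
Why: Second directed ortho metalation; with C2 blocked by silicon, the stronger director (O-carbamate over OMOM) should send lithium to C6, and cold borylation traps it as the pinacol boronate.

Step 5
Reactants: 8 1-(2,4-dihydroxy-6-methoxyphenyl)ethan-1-one
Product: 9 1-[2-hydroxy-6-methoxy-4-(methoxymethoxy)phenyl]ethan-1-one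
Conditions: MOMCl (1.05 equiv), K2CO3, acetone, rt
Reagents that add atoms: chloromethyl methyl ether (MOMCl), COCCl
Why: Selective Williamson-type O-alkylation; the 2-OH is locked in a hydrogen bond to the ketone, so only the 4-OH should be alkylated.

Step 6
Reactants: 9 1-[2-hydroxy-6-methoxy-4-(methoxymethoxy)phenyl]ethan-1-one
Product: 10 (E)-3-(dimethylamino)-1-[2-hydroxy-6-methoxy-4-(methoxymethoxy)phenyl]prop-2-en-1-one
Conditions: Me2NCH(OMe)2, toluene, 95 °C
Reagents that add atoms: N,N-dimethylformamide dimethyl acetal, COC(OC)N(C)C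
Why: Condensation of a methyl ketone with DMF dimethyl acetal gives the (E)-enaminone, the standard one-carbon extension toward chromones.

Step 7
Reactants: 10 (E)-3-(dimethylamino)-1-[2-hydroxy-6-methoxy-4-(methoxymethoxy)phenyl]prop-2-en-1-one
Product: 11 3-iodo-5-methoxy-7-(methoxymethoxy)-4H-chromen-4-one
Conditions: iodine, pyridine, CHCl3, rt
Reagents that add atoms: iodine, [I][I]
Why: Iodine-mediated cyclisation of an o-hydroxyaryl enaminone; α-iodination gives an iminium ion, the phenol adds to it (6-endo closure of ring C) and dimethylamine leaves, while pyridine keeps the medium non-acidic for the MOM ether.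

Step 8
Reactants: 7 3-(methoxymethoxy)-6-(4,4,5,5-tetramethyl-1,3,2-dioxaborolan-2-yl)-2-(trimethylsilyl)phenyl N,N-diethylcarbamate; 11 3-iodo-5-methoxy-7-(methoxymethoxy)-4H-chromen-4-one
Product: 12 6-[5-methoxy-7-(methoxymethoxy)-4-oxo-4H-chromen-3-yl]-3-(methoxymethoxy)-2-(trimethylsilyl)phenyl N,N-diethylcarbamate
Conditions: Pd(dppf)Cl2 (5 mol %), K2CO3, 1,4-dioxane/H2O, 80 °C
Reagents that add atoms: none
Why: Suzuki–Miyaura coupling; oxidative addition into the activated C3–I bond is fast, the aryl–SiMe3, carbamate and MOM groups are inert to aqueous carbonate, and the C3–C1' bond of the isoflavonoid skeleton results.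

Step 9
Reactants: 12 6-[5-methoxy-7-(methoxymethoxy)-4-oxo-4H-chromen-3-yl]-3-(methoxymethoxy)-2-(trimethylsilyl)phenyl N,N-diethylcarbamate
Product: 14 6-[(3R,4R)-4-hydroxy-5-methoxy-7-(methoxymethoxy)chroman-3-yl]-3-(methoxymethoxy)-2-(trimethylsilyl)phenyl N,N-diethylcarbamate, via racemising isoflavanone 13 (not isolated)
Conditions: RuCl[(R,R)-TsDPEN](p-cymene) (5 mol %), HCO2H/Et3N (amine-rich), EtOAc, 45 °C
Reagents that add atoms: none
Why: Noyori–Ikariya asymmetric transfer hydrogenation cascade with dynamic kinetic resolution; the ruthenium hydride first saturates C2=C3, isoflavanone 13 racemises at C3 through its enol under Et3N, and the (R,R)-catalyst should reduce only the (3R)-ketone to the (4R)-alcohol (the sense known for aryl ketones), cis to the aryl group, which fixes C3 as R.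

Step 10
Reactants: 14 6-[(3R,4R)-4-hydroxy-5-methoxy-7-(methoxymethoxy)chroman-3-yl]-3-(methoxymethoxy)-2-(trimethylsilyl)phenyl N,N-diethylcarbamate
Product: 15 6-[(3R)-5-methoxy-7-(methoxymethoxy)chroman-3-yl]-3-(methoxymethoxy)-2-(trimethylsilyl)phenyl N,N-diethylcarbamate
Conditions: H2 (1 atm), 10% Pd/C, EtOAc/EtOH, rt, no acid
Reagents that add atoms: none
Why: Hydrogenolysis of a benzylic alcohol activated by the ortho OMe and para OMOM groups; C3 is not involved and keeps its configuration, and any 15 already formed in step 9 by in situ deoxygenation converges here.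

Step 11
Reactants: 15 6-[(3R)-5-methoxy-7-(methoxymethoxy)chroman-3-yl]-3-(methoxymethoxy)-2-(trimethylsilyl)phenyl N,N-diethylcarbamate
Product: 16 6-[(3R)-5-methoxy-7-(methoxymethoxy)chroman-3-yl]-3-(methoxymethoxy)-2-(trimethylsilyl)phenol
Conditions: LiAlH4, THF, 0 °C → reflux; Na2SO4·10H2O quench (no acid)
Reagents that add atoms: none
Why: Reductive cleavage of an aryl O-carbamate (hydride addition to the carbamoyl C=O, loss of phenoxide); the substrate otherwise holds only ethers, acetals and a C–Si bond, all inert to hydride, so the 2'-OH alone is unmasked.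

Step 12
Reactants: 16 6-[(3R)-5-methoxy-7-(methoxymethoxy)chroman-3-yl]-3-(methoxymethoxy)-2-(trimethylsilyl)phenol
Product: 17 6-[(3R)-5-methoxy-7-(methoxymethoxy)chroman-3-yl]-3-(methoxymethoxy)-2-(trimethylsilyl)phenyl trifluoromethanesulfonate
Conditions: Tf2O, pyridine, CH2Cl2, −20 → 0 °C
Reagents that add atoms: trifluoromethanesulfonic anhydride, O=S(=O)(OS(=O)(=O)C(F)(F)F)C(F)(F)F
Why: O-Triflation of the only free phenol completes the o-silylaryl triflate, and the buffered cold medium spares the MOM ethers and the C–Si bond.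

Step 13
Reactants: 17 6-[(3R)-5-methoxy-7-(methoxymethoxy)chroman-3-yl]-3-(methoxymethoxy)-2-(trimethylsilyl)phenyl trifluoromethanesulfonate; 18 3-methylbut-2-enal
Product: 22 (3R)-5-methoxy-7-(methoxymethoxy)-3-[5-(methoxymethoxy)-2,2-dimethyl-2H-chromen-8-yl]chroman, via aryne 19 (not isolated), via benzoxete 20 (not isolated), via o-quinone methide 21 (not isolated)
Conditions: 18 (10 equiv), CsF (3 equiv), MeCN, rt → 40 °C
Reagents that add atoms: none
Why: Fluoride attacks the C3' silicon and triflate leaves from C2' (fluoride-induced 1,2-elimination of an o-silylaryl triflate), giving aryne 19 across C2'–C3' of ring B. The carbonyl oxygen of 18 adds to C2' and the C3' carbanion closes on the carbonyl carbon, a formal [2+2] cycloaddition that makes the aryl–O and aryl–CH bonds together in benzoxete 20. Strain-driven 4π electrocyclic opening of 20 gives o-quinone methide 21, whose (Z)-oxatriene closes ring D by a thermal disrotatory oxa-6π electrocyclisation (oxygen onto C(CH3)2) with rearomatisation of ring B, while the (E)-isomer can re-enter through 20. The closest known reaction type is the annulation of arynes from o-silylaryl triflates with α,β-unsaturated aldehydes to 2H-chromenes. The selectivity needed is regiochemical and is secured by the C4' OMOM group, whose σ-withdrawal distorts the aryne so that C2' is the electrophilic end and the developing charge sits at C3' next to oxygen, while the C1' alkyl group exerts no opposing electronic bias. No lasting stereocentre is made (the oxete carbon is erased on opening), C3 carries no acidifying group and is untouched, the MOM ethers leave no acidic OH, and the excess of 18 should outrun capture of 21 by a second aryne.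

Step 14
Reactants: 22 (3R)-5-methoxy-7-(methoxymethoxy)-3-[5-(methoxymethoxy)-2,2-dimethyl-2H-chromen-8-yl]chroman
Product: 23 (3R)-3-(5-hydroxy-2,2-dimethyl-2H-chromen-8-yl)-5-methoxychroman-7-ol
Conditions: aq HCl (cat.), MeOH, 40 °C
Reagents that add atoms: none
Why: Acid-catalysed transacetalisation of both aryl MOM ethers to methanol, conditions with close precedent beside 2,2-dimethyl-2H-chromenes; the methyl ether and C3 are unaffected.

## Compound list

| No. | Name | SMILES | Role |
|---|---|---|---|
| 1 | resorcinol | Oc1cccc(O)c1 | starting material |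
| 2 | 3-hydroxyphenyl N,N-diethylcarbamate | CCN(CC)C(=O)Oc1cccc(O)c1 | intermediate |
| 3 | 3-(methoxymethoxy)phenyl N,N-diethylcarbamate | CCN(CC)C(=O)Oc1cccc(OCOC)c1 | intermediate |
| 4 | 2-lithio-3-(methoxymethoxy)phenyl N,N-diethylcarbamate | CCN(CC)C(=O)Oc1cccc(OCOC)c1[Li] | intermediate |
| 5 | 3-(methoxymethoxy)-2-(trimethylsilyl)phenyl N,N-diethylcarbamate | CCN(CC)C(=O)Oc1cccc(OCOC)c1[Si](C)(C)C | intermediate |
| 6 | 6-lithio-3-(methoxymethoxy)-2-(trimethylsilyl)phenyl N,N-diethylcarbamate | CCN(CC)C(=O)Oc1c([Li])ccc(OCOC)c1[Si](C)(C)C | intermediate |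
| 7 | 3-(methoxymethoxy)-6-(4,4,5,5-tetramethyl-1,3,2-dioxaborolan-2-yl)-2-(trimethylsilyl)phenyl N,N-diethylcarbamate | CCN(CC)C(=O)Oc1c(B2OC(C)(C)C(C)(C)O2)ccc(OCOC)c1[Si](C)(C)C | intermediate |
| 8 | 1-(2,4-dihydroxy-6-methoxyphenyl)ethan-1-one | CC(=O)c1c(O)cc(O)cc1OC | starting material |
| 9 | 1-[2-hydroxy-6-methoxy-4-(methoxymethoxy)phenyl]ethan-1-one | CC(=O)c1c(O)cc(OCOC)cc1OC | intermediate |
| 10 | (E)-3-(dimethylamino)-1-[2-hydroxy-6-methoxy-4-(methoxymethoxy)phenyl]prop-2-en-1-one | CN(C)/C=C/C(=O)c1c(O)cc(OCOC)cc1OC | intermediate |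
| 11 | 3-iodo-5-methoxy-7-(methoxymethoxy)-4H-chromen-4-one | Ic1coc2cc(OCOC)cc(OC)c2c1=O | intermediate |
| 12 | isoflavone: 6-[5-methoxy-7-(methoxymethoxy)-4-oxo-4H-chromen-3-yl]-3-(methoxymethoxy)-2-(trimethylsilyl)phenyl N,N-diethylcarbamate | COCOc1cc(OC)c2c(=O)c(-c3ccc(OCOC)c([Si](C)(C)C)c3OC(=O)N(CC)CC)coc2c1 | intermediate |
| 13 | isoflavanone, racemising at C3: 6-[5-methoxy-7-(methoxymethoxy)-4-oxochroman-3-yl]-3-(methoxymethoxy)-2-(trimethylsilyl)phenyl N,N-diethylcarbamate | COc1cc(OCOC)cc2c1C(=O)C(c1ccc(OCOC)c([Si](C)(C)C)c1OC(=O)N(CC)CC)CO2 | intermediate |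
| 14 | cis-isoflavan-4-ol: 6-[(3R,4R)-4-hydroxy-5-methoxy-7-(methoxymethoxy)chroman-3-yl]-3-(methoxymethoxy)-2-(trimethylsilyl)phenyl N,N-diethylcarbamate | COc1cc(OCOC)cc2c1[C@H](O)[C@H](c1ccc(OCOC)c([Si](C)(C)C)c1OC(=O)N(CC)CC)CO2 | intermediate |
| 15 | 6-[(3R)-5-methoxy-7-(methoxymethoxy)chroman-3-yl]-3-(methoxymethoxy)-2-(trimethylsilyl)phenyl N,N-diethylcarbamate | COc1cc(OCOC)cc2c1C[C@H](c1ccc(OCOC)c([Si](C)(C)C)c1OC(=O)N(CC)CC)CO2 | intermediate |
| 16 | 6-[(3R)-5-methoxy-7-(methoxymethoxy)chroman-3-yl]-3-(methoxymethoxy)-2-(trimethylsilyl)phenol | COc1cc(OCOC)cc2c1C[C@H](c1ccc(OCOC)c([Si](C)(C)C)c1O)CO2 | intermediate |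
| 17 | 6-[(3R)-5-methoxy-7-(methoxymethoxy)chroman-3-yl]-3-(methoxymethoxy)-2-(trimethylsilyl)phenyl trifluoromethanesulfonate | COc1cc(OCOC)cc2c1C[C@H](c1ccc(OCOC)c([Si](C)(C)C)c1OS(=O)(=O)C(F)(F)F)CO2 | intermediate |
| 18 | 3-methylbut-2-enal (prenal) | CC(C)=CC=O | starting material |
| 19 | ring B aryne (C2'≡C3'): (3R)-5-methoxy-7-(methoxymethoxy)-3-[4-(methoxymethoxy)-2,3-didehydrophenyl]chroman | COc1cc(OCOC)cc2c1C[C@H](C1=CC=C(OCOC)C#C1)CO2 | intermediate |
| 20 | ring B-fused 2H-benzoxete, O on C2', CH(CH=C(CH3)2) on C3', (3R), both epimers at the oxete carbon | COc1cc(OCOC)cc2c1C[C@H](c1ccc(OCOC)c3c1OC3C=C(C)C)CO2 | intermediate |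
| 21 | (Z)-o-quinone methide, C2'=O and C3'=CH–CH=C(CH3)2, (3R) | COc1cc(OCOC)cc2c1C[C@H](C1=CC=C(OCOC)/C(=C/C=C(C)C)C1=O)CO2 | intermediate |
| 22 | (3R)-5-methoxy-7-(methoxymethoxy)-3-[5-(methoxymethoxy)-2,2-dimethyl-2H-chromen-8-yl]chroman | COc1cc(OCOC)cc2c1C[C@H](c1ccc(OCOC)c3c1OC(C)(C)C=C3)CO2 | intermediate |
| 23 | (3R)-3-(5-hydroxy-2,2-dimethyl-2H-chromen-8-yl)-5-methoxychroman-7-ol | COc1cc(O)cc2c1C[C@H](c1ccc(O)c3c1OC(C)(C)C=C3)CO2 | target |

## Step count and risks

Total step count: 14. Longest linear sequence: 11 (steps 1–4, then 8–14).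

**1. Step 13.**
- *What may go wrong:* attack at the C2' terminus, which is flanked by the secondary alkyl group, may be slow. Other processes could then take over: an ene reaction of the aryne with the methyl groups of 18, interception by O1 or by electron-rich ring A of the same molecule, protonation of the aryl anion by the solvent, or capture of the o-quinone methide by a second aryne.
- *Fallback (aromatic propargyl Claisen route, known chemistry):* it sets out from 16.
  - Protodesilylation with TBAF in wet THF gives the desilylated 2'-phenol F1.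
  - Copper-catalysed O-alkylation with 3-chloro-3-methylbut-1-yne (DBU, cat. CuCl2, MeCN, 0 °C) gives the 1,1-dimethylpropargyl ether F2.
  - Heating in N,N-diethylaniline at about 140 °C triggers the thermal propargyl Claisen rearrangement–cyclisation cascade onto C3', the only free ortho position of the 2'-oxygen.
  - The route is rejoined at 22.

**2. Step 9.**
- *What may go wrong:* the ketone is a doubly donor-substituted vinylogous ester next to the 5-OMe group, and ring B is bulky. Hydride transfer may stall at the isoflavanone stage. Racemisation may also lag behind reduction, which would erode the enantiomeric purity and the cis selectivity.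
- *Fallback (asymmetric hydrogenation of an alkene instead of a ketone):* it sets out from 12.
  - NaBH4 in THF/EtOH gives the racemic isoflavan-4-ol F3.
  - PPTS in toluene at 60 °C dehydrates this electron-rich benzylic alcohol to the isoflav-3-ene F4.
  - Hydrogenation with [Ir(cod)((S)-tBu-PHOX)]BArF under H2 (50 bar, CH2Cl2) sets C3. The ligand antipode that delivers R is to be fixed in a pilot run.
  - The route is rejoined at 15, bypassing step 10 as well.

**3. Step 12.**
- *What may go wrong:* sulfonylation of a phenol wedged between SiMe3 and the chromanyl group may stall. Protodesilylation by the pyridinium salt or attack of the anhydride on the MOM acetals could then compete.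
- *Fallback (no isolated precursor, activation in the flask):* it sets out from 16.
  - Compound 16 is treated with nonafluorobutanesulfonyl fluoride, Cs2CO3 and 18 in MeCN.
  - The slim S–F electrophile should form the nonaflate F5, and the fluoride released in this sulfonylation triggers the elimination at once to aryne 19.
  - Aryne 19 runs through 20 and 21, and the route is rejoined at 22.

## Further compounds

F1 | step 13 | 2-[(3R)-5-methoxy-7-(methoxymethoxy)chroman-3-yl]-5-(methoxymethoxy)phenol | COc1cc(OCOC)cc2c1C[C@H](c1ccc(OCOC)cc1O)CO2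
F2 | step 13 | (3R)-5-methoxy-7-(methoxymethoxy)-3-[4-(methoxymethoxy)-2-(2-methylbut-3-yn-2-yloxy)phenyl]chroman | COc1cc(OCOC)cc2c1C[C@H](c1ccc(OCOC)cc1OC(C)(C)C#C)CO2
F3 | step 9 | racemic 6-[4-hydroxy-5-methoxy-7-(methoxymethoxy)chroman-3-yl]-3-(methoxymethoxy)-2-(trimethylsilyl)phenyl N,N-diethylcarbamate | COc1cc(OCOC)cc2c1C(O)C(c1ccc(OCOC)c([Si](C)(C)C)c1OC(=O)N(CC)CC)CO2
F4 | step 9 | 6-[5-methoxy-7-(methoxymethoxy)-2H-chromen-3-yl]-3-(methoxymethoxy)-2-(trimethylsilyl)phenyl N,N-diethylcarbamate | COc1cc(OCOC)cc2c1C=C(c1ccc(OCOC)c([Si](C)(C)C)c1OC(=O)N(CC)CC)CO2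
F5 | step 12 | 6-[(3R)-5-methoxy-7-(methoxymethoxy)chroman-3-yl]-3-(methoxymethoxy)-2-(trimethylsilyl)phenyl nonafluorobutane-1-sulfonate | COc1cc(OCOC)cc2c1C[C@H](c1ccc(OCOC)c([Si](C)(C)C)c1OS(=O)(=O)C(F)(F)C(F)(F)C(F)(F)C(F)(F)F)CO2
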